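The carbocycle is closed by joining the ring methylene C1 to C6, the ring carbon that carries the side chain; once the C2–C3 epoxide is read as an alkene this bond is doubly allylic (C2=C3 and C7=C14), and O5 lies cis to the side chain. The precursor is a 2,5-dihydrofuran (O4–C1) linked through C4–C5 to a six-membered cyclic allylsiloxane (O5–Si–C14). A silyl triflate opens the dihydrofuran to a Z allyl cation that is captured by C6 of the tethered allylsilane. One operation forms the ring and both alkenes, sets C6 cis to O5 because the temporary siloxane ring holds O5 in the alkene plane, silylates O4 and unmasks O5 for a directed epoxidation.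

Key step: step 11

Atom labels used below: C1 ring CH2; C2 and C3 the epoxide carbons (C3 bears the methyl group); C4 and C5 the two angelate-bearing carbons with oxygens O4 and O5; C6 the ring CH bearing the side chain; C7(=C14H2); C8 the acetoxy carbon; C9–C11 the prenyl unit.

Assumption: in step 2 the (S)-BINOL/Ti(Oi-Pr)4 catalyst is taken to give the (5R,1'R) adduct; if the opposite sense of induction is found, (R)-BINOL is used instead.

Step 1
Reactants: 1 4-methylfuran-2(5H)-one
Product: 2 trimethyl[(4-methylfuran-2-yl)oxy]silane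
Conditions: Me3SiOTf, Et3N, Et2O, 0 °C
Reagents that add atoms: trimethylsilyl trifluoromethanesulfonate, C[Si](C)(C)OS(=O)(=O)C(F)(F)F
Why: Soft enolisation at the γ-carbon and O-silylation should give the aromatic 2-silyloxyfuran (silyl dienol ether formation).

Step 2
Reactants: 2 trimethyl[(4-methylfuran-2-yl)oxy]silane, 3 prop-2-enal (acrolein)
Product: 5 (5R)-5-[(1R)-1-hydroxyprop-2-en-1-yl]-4-methylfuran-2(5H)-one, via O-trimethylsilyl aldol adduct 4 (not isolated)
Conditions: Ti(Oi-Pr)4 (20 mol %), (S)-BINOL (20 mol %), Et2O, −20 °C; then aq HCl, THF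
Reagents that add atoms: none
Why: The silyloxyfuran should add through its γ-carbon to the carbonyl group of the titanium-bound aldehyde (vinylogous Mukaiyama aldol reaction), the Lewis acid pathway favouring the threo adduct and the BINOL ligand choosing the enantioface, which sets C4 and C5.

Step 3
Reactants: 5 (5R)-5-[(1R)-1-hydroxyprop-2-en-1-yl]-4-methylfuran-2(5H)-one
Product: 6 (2Z,4R,5R)-3-methylhepta-2,6-diene-1,4,5-triol
Conditions: i-Bu2AlH (4 equiv), CH2Cl2, −78 to 0 °C; aq potassium sodium tartrate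
Reagents that add atoms: none
Why: 1,2-Reduction of the unsaturated lactone (i-Bu2AlH reduction of an enoate) should give the ene-diol whose Z geometry is inherited from the ring, with no stereocentre touched.

Step 4
Reactants: 6 (2Z,4R,5R)-3-methylhepta-2,6-diene-1,4,5-triol
Product: 7 (1R)-1-[(2R)-3-methyl-2,5-dihydrofuran-2-yl]prop-2-en-1-ol
Conditions: PPh3, DIAD, THF, 0 °C to rt
Reagents that add atoms: none
Why: The primary allylic hydroxyl should be activated fastest and displaced by O4 in a 5-exo-tet closure that the Z alkene preorganises (Mitsunobu cyclodehydration), which leaves O5 as the only free hydroxyl.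

Step 5
Reactants: 8 4-methylpent-3-enoic acid
Product: 10 N-methoxy-N,4-dimethylpent-3-enamide, via acyl imidazole 9 (not isolated)
Conditions: 1,1'-carbonyldiimidazole, CH2Cl2, rt; then MeNH(OMe)·HCl
Reagents that add atoms: N,O-dimethylhydroxylamine hydrochloride, CNOC.Cl
Why: Activation as the acyl imidazole and aminolysis should give the Weinreb amide under conditions mild enough to keep the β,γ-alkene in place (amide coupling).

Step 6
Reactants: 10 N-methoxy-N,4-dimethylpent-3-enamide, 11 prop-1-yn-1-ylmagnesium bromide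
Product: 12 7-methyloct-6-en-2-yn-4-one
Conditions: THF, −20 to 0 °C; aq NH4Cl
Reagents that add atoms: none
Why: The chelated tetrahedral adduct should stop at the ketone stage (Weinreb ketone synthesis).

Step 7
Reactants: 12 7-methyloct-6-en-2-yn-4-one
Product: 13 (4S)-7-methyloct-6-en-2-yn-4-ol
Conditions: Ru[(S,S)-TsDPEN](p-cymene) (1 mol %), i-PrOH, 25 °C
Reagents that add atoms: none
Why: Base-free Noyori asymmetric transfer hydrogenation of an alkynyl ketone should deliver hydride to one carbonyl face, the alkynyl group playing the role of the unsaturated substituent, which sets C8 as S.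

Step 8
Reactants: 13 (4S)-7-methyloct-6-en-2-yn-4-ol, 14 (chloromethyl)dimethyl(propan-2-yloxy)silane
Product: 17 (4Z,5S)-4-ethylidene-2,2-dimethyl-5-(3-methylbut-2-en-1-yl)-1,2-oxasilolane, via Grignard reagent 15 (not isolated), via open-chain isopropoxysilyl alcohol 16 (not isolated)
Conditions: 14, Mg, THF, 40 °C; then 13, CuI (10 mol %), Et2O/THF, reflux; aq NH4Cl; PPTS (cat.), toluene, 60 °C
Reagents that add atoms: none
Why: The magnesium alkoxide of 13 should direct a copper-catalysed anti-carbomagnesiation that places the silylmethyl group on the alkyne carbon next to the carbinol, and the hydroxyl then displaces isopropoxide at silicon to close the five-membered siloxane; the ethylidene geometry is of no consequence because that carbon is lost in step 10.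

Step 9
Reactants: 17 (4Z,5S)-4-ethylidene-2,2-dimethyl-5-(3-methylbut-2-en-1-yl)-1,2-oxasilolane, 7 (1R)-1-[(2R)-3-methyl-2,5-dihydrofuran-2-yl]prop-2-en-1-ol
Product: 19 (2Z,4S)-3-{[dimethyl({(1R)-1-[(2R)-3-methyl-2,5-dihydrofuran-2-yl]prop-2-en-1-yl}oxy)silyl]methyl}-7-methylocta-2,6-dien-4-yl acetate, via chlorosilane acetate 18 (not isolated)
Conditions: AcCl (1.0 equiv), Et4NCl (cat.), CH2Cl2, 0 °C to rt; volatiles removed; then 7, imidazole, CH2Cl2, 0 °C
Reagents that add atoms: acetyl chloride, CC(=O)Cl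
Why: The strained Si–O bond of the oxasilolane should be cleaved by the acyl chloride (acylative cleavage of an alkoxysilane), which installs the C8 acetate and a chlorosilane in one operation, and the chlorosilane then silylates O5 of 7 (silyl ether formation).

Step 10
Reactants: 19 (2Z,4S)-3-{[dimethyl({(1R)-1-[(2R)-3-methyl-2,5-dihydrofuran-2-yl]prop-2-en-1-yl}oxy)silyl]methyl}-7-methylocta-2,6-dien-4-yl acetate
Product: 20 (1S)-1-{(6R)-2,2-dimethyl-6-[(2R)-3-methyl-2,5-dihydrofuran-2-yl]-3,6-dihydro-2H-1,2-oxasilin-4-yl}-4-methylpent-3-en-1-yl acetate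
Conditions: second-generation Grubbs catalyst RuCl2(=CHPh)(PCy3)(H2IMes) (5 mol %), CH2Cl2, 40 °C
Reagents that add atoms: none
Why: Silicon-tethered ring-closing metathesis between the C6 vinyl group and the ethylidene unit should form the C6=C7 bond inside a six-membered allylsiloxane with loss of propene, the other alkenes being trisubstituted and unable to close an unstrained ring.

Step 11
Reactants: 20 (1S)-1-{(6R)-2,2-dimethyl-6-[(2R)-3-methyl-2,5-dihydrofuran-2-yl]-3,6-dihydro-2H-1,2-oxasilin-4-yl}-4-methylpent-3-en-1-yl acetate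
Product: 22 (3S)-2-[(1S,5R,6R)-6-hydroxy-4-methyl-5-(triethylsilyloxy)cyclohex-3-en-1-yl]-6-methylhepta-1,5-dien-3-yl acetate, via cyclised silyl triflate 21 (not isolated)
Conditions: Et3SiOTf (1.5 equiv), 2,6-di-tert-butyl-4-methylpyridine, CH2Cl2, −78 to −40 °C, 20 added slowly; then aq NaHCO3, THF, 25 °C
Reagents that add atoms: triethylsilyl trifluoromethanesulfonate, CC[Si](CC)(CC)OS(=O)(=O)C(F)(F)F
Why: Proposed new method: Et3SiOTf should silylate the dihydrofuran oxygen O4, the most basic site, and the oxonium ion should ionise at the primary allylic C1–O bond to a Z-configured C1–C2–C3 allyl cation that keeps O4 as its triethylsilyl ether, after which the C6=C7 bond of the allylsiloxane attacks C1 and the β-silyl cation at C7 collapses to the C7=C14 methylene by loss of silicon; the closest known reaction type is the Lewis acid promoted Hosomi–Sakurai allylation of allylic ethers and acetates, here intramolecular and fed by opening of a cyclic allylic ether. The cyclohexene closes in a 6-exo-trig mode at the C6=C7 bond with the allyl cation unit C1–C3 inside the new ring, which only the Z cation delivered by the five-membered ring allows. C6 is the only new stereocentre: C1 is tethered through C4 and must add to the face of C6=C7 on which C4 lies, while the siloxane ring holds O5 close to the alkene plane, so C7 and O5 should end up cis and silicon leaves from the opposite face (anti SE2'). The step needs site-selective ionisation of C1–O4 over the allylic C8 acetate and the C5–O5 siloxane, which the basicity of the ether oxygen and the tertiary terminus C3 of the cation should secure, and attack at C1 and not C3, which ring size enforces. Slow addition of 20 to excess silyl triflate and hindered base should keep the alkoxysilyl triflate 21 from silylating unreacted 20, and mild aqueous hydrolysis then frees O5 while the triethylsilyl ether at O4 stays.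

Step 12
Reactants: 22 (3S)-2-[(1S,5R,6R)-6-hydroxy-4-methyl-5-(triethylsilyloxy)cyclohex-3-en-1-yl]-6-methylhepta-1,5-dien-3-yl acetate
Product: 23 (3S)-2-[(1S,2S,3R,4S,6S)-3-hydroxy-1-methyl-2-(triethylsilyloxy)-7-oxabicyclo[4.1.0]heptan-4-yl]-6-methylhepta-1,5-dien-3-yl acetate
Conditions: VO(acac)2 (5 mol %), t-BuOOH (1.5 equiv), CH2Cl2, 0 °C to rt
Reagents that add atoms: tert-butyl hydroperoxide, CC(C)(C)OO
Why: The homoallylic C5 hydroxyl should bind vanadium and deliver oxygen to the ring alkene from its own face, anti to the C4 silyl ether (hydroxyl-directed epoxidation), which sets C2 and C3; the C7=C14 alkene is deactivated by its allylic acetate and the prenyl alkene is not directed.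

Step 13
Reactants: 23 (3S)-2-[(1S,2S,3R,4S,6S)-3-hydroxy-1-methyl-2-(triethylsilyloxy)-7-oxabicyclo[4.1.0]heptan-4-yl]-6-methylhepta-1,5-dien-3-yl acetate
Product: 24 (3S)-2-[(1R,2S,3R,4S,6S)-2,3-dihydroxy-1-methyl-7-oxabicyclo[4.1.0]heptan-4-yl]-6-methylhepta-1,5-dien-3-yl acetate
Conditions: Bu4NF (1.2 equiv), AcOH (1.2 equiv), THF, 0 °C
Reagents that add atoms: none
Why: Buffered fluoride should cleave the triethylsilyl ether (desilylation) without acetate loss, epoxide opening or epoxide migration.

Step 14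
Reactants: 24 (3S)-2-[(1R,2S,3R,4S,6S)-2,3-dihydroxy-1-methyl-7-oxabicyclo[4.1.0]heptan-4-yl]-6-methylhepta-1,5-dien-3-yl acetate
Product: 25 (1S,2S,3R,4S,6S)-4-[(3S)-3-(acetyloxy)-6-methylhepta-1,5-dien-2-yl]-1-methyl-7-oxabicyclo[4.1.0]heptane-2,3-diyl bis[(2Z)-2-methylbut-2-enoate]
Conditions: LiN(SiMe3)2 (2.1 equiv), THF, −78 °C; then angelic anhydride (3 equiv), −78 to −20 °C; aq NH4Cl
Reagents that add atoms: (2Z)-2-methylbut-2-enoic anhydride (angelic anhydride), C/C=C(/C)C(=O)OC(=O)/C(C)=C\C
Why: Acylation of the lithium alkoxides with the anhydride at low temperature (alkoxide esterification) should esterify both hindered hydroxyls without Z-to-E isomerisation of the angelate, since no nucleophilic catalyst is present.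

Compound list
1 | 4-methylfuran-2(5H)-one | CC1=CC(=O)OC1 | starting material
2 | trimethyl[(4-methylfuran-2-yl)oxy]silane | Cc1coc(O[Si](C)(C)C)c1 | intermediate
3 | prop-2-enal (acrolein) | C=CC=O | starting material
4 | (5R)-4-methyl-5-[(1R)-1-(trimethylsilyloxy)prop-2-en-1-yl]furan-2(5H)-one | C=C[C@@H](O[Si](C)(C)C)[C@@H]1OC(=O)C=C1C | intermediate
5 | (5R)-5-[(1R)-1-hydroxyprop-2-en-1-yl]-4-methylfuran-2(5H)-one | C=C[C@@H](O)[C@@H]1OC(=O)C=C1C | intermediate
6 | (2Z,4R,5R)-3-methylhepta-2,6-diene-1,4,5-triol | C=C[C@@H](O)[C@H](O)/C(C)=C\CO | intermediate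
7 | (1R)-1-[(2R)-3-methyl-2,5-dihydrofuran-2-yl]prop-2-en-1-ol | C=C[C@@H](O)[C@@H]1OCC=C1C | intermediate
8 | 4-methylpent-3-enoic acid | CC(C)=CCC(=O)O | starting material
9 | 1-(1H-imidazol-1-yl)-4-methylpent-3-en-1-one | CC(C)=CCC(=O)n1ccnc1 | intermediate
10 | N-methoxy-N,4-dimethylpent-3-enamide | CON(C)C(=O)CC=C(C)C | intermediate
11 | prop-1-yn-1-ylmagnesium bromide | CC#C[Mg]Br | starting material
12 | 7-methyloct-6-en-2-yn-4-one | CC#CC(=O)CC=C(C)C | intermediate
13 | (4S)-7-methyloct-6-en-2-yn-4-ol | CC#C[C@@H](O)CC=C(C)C | intermediate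
14 | (chloromethyl)dimethyl(propan-2-yloxy)silane | CC(C)O[Si](C)(C)CCl | starting material
15 | {[dimethyl(propan-2-yloxy)silyl]methyl}magnesium chloride | CC(C)O[Si](C)(C)C[Mg]Cl | intermediate
16 | (2Z,4S)-3-{[dimethyl(propan-2-yloxy)silyl]methyl}-7-methylocta-2,6-dien-4-ol | C/C=C(\C[Si](C)(C)OC(C)C)[C@@H](O)CC=C(C)C | intermediate
17 | (4Z,5S)-4-ethylidene-2,2-dimethyl-5-(3-methylbut-2-en-1-yl)-1,2-oxasilolane | C/C=C1\C[Si](C)(C)O[C@H]1CC=C(C)C | intermediate
18 | (2Z,4S)-3-{[chloro(dimethyl)silyl]methyl}-7-methylocta-2,6-dien-4-yl acetate | CC(=O)O[C@@H](CC=C(C)C)/C(C[Si](C)(C)Cl)=C/C | intermediate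
19 | (2Z,4S)-3-{[dimethyl({(1R)-1-[(2R)-3-methyl-2,5-dihydrofuran-2-yl]prop-2-en-1-yl}oxy)silyl]methyl}-7-methylocta-2,6-dien-4-yl acetate | C=C[C@@H](O[Si](C)(C)C/C(=C\C)[C@H](CC=C(C)C)OC(C)=O)[C@@H]1OCC=C1C | intermediate
20 | (1S)-1-{(6R)-2,2-dimethyl-6-[(2R)-3-methyl-2,5-dihydrofuran-2-yl]-3,6-dihydro-2H-1,2-oxasilin-4-yl}-4-methylpent-3-en-1-yl acetate | CC(=O)O[C@@H](CC=C(C)C)C1=C[C@@H](O[Si](C)(C)C1)[C@@H]2OCC=C2C | intermediate
21 | 22 carrying a dimethyl(trifluoromethanesulfonyloxy)silyl group on O5 | C=C([C@H](CC=C(C)C)OC(C)=O)[C@@H]1CC=C(C)[C@@H](O[Si](CC)(CC)CC)[C@@H]1O[Si](C)(C)OS(=O)(=O)C(F)(F)F | intermediate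
22 | (3S)-2-[(1S,5R,6R)-6-hydroxy-4-methyl-5-(triethylsilyloxy)cyclohex-3-en-1-yl]-6-methylhepta-1,5-dien-3-yl acetate | C=C([C@H](CC=C(C)C)OC(C)=O)[C@@H]1CC=C(C)[C@@H](O[Si](CC)(CC)CC)[C@@H]1O | intermediate
23 | (3S)-2-[(1S,2S,3R,4S,6S)-3-hydroxy-1-methyl-2-(triethylsilyloxy)-7-oxabicyclo[4.1.0]heptan-4-yl]-6-methylhepta-1,5-dien-3-yl acetate | C=C([C@H](CC=C(C)C)OC(C)=O)[C@@H]1C[C@@H]2O[C@]2(C)[C@@H](O[Si](CC)(CC)CC)[C@@H]1O | intermediate
24 | (3S)-2-[(1R,2S,3R,4S,6S)-2,3-dihydroxy-1-methyl-7-oxabicyclo[4.1.0]heptan-4-yl]-6-methylhepta-1,5-dien-3-yl acetate | C=C([C@H](CC=C(C)C)OC(C)=O)[C@@H]1C[C@@H]2O[C@]2(C)[C@@H](O)[C@@H]1O | intermediate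
25 | (1S,2S,3R,4S,6S)-4-[(3S)-3-(acetyloxy)-6-methylhepta-1,5-dien-2-yl]-1-methyl-7-oxabicyclo[4.1.0]heptane-2,3-diyl bis[(2Z)-2-methylbut-2-enoate] | C=C([C@H](CC=C(C)C)OC(C)=O)[C@@H]1C[C@@H]2O[C@]2(C)[C@@H](OC(=O)/C(C)=C\C)[C@@H]1OC(=O)/C(C)=C\C | target

Total step count: 14. Longest linear sequence: 10 steps (steps 5–14 from 8; the branch from 1 through steps 1–4 and 9–14 is equally long).

Steps most likely to fail

Step 11 (Proposed new method). The silyl triflate may fail to ionise the dihydrofuran at C1–O4, or the alkoxysilyl triflate formed after ring closure may pass its silicon to other oxygens, so that O4 and O5 are no longer differentiated. The fallback uses established chemistry, sets out from 5 and returns at 22.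
- 5 is protected at O5 with 4-methoxybenzyl trichloroacetimidate and catalytic camphorsulfonic acid to give the 4-methoxybenzyl ether (5R)-5-{(1R)-1-[(4-methoxybenzyl)oxy]prop-2-en-1-yl}-4-methylfuran-2(5H)-one F1.
- i-Bu2AlH reduction gives the Z diol (2Z,4R,5R)-5-[(4-methoxybenzyl)oxy]-3-methylhepta-2,6-diene-1,4-diol F2.
- Ac2O with 2,4,6-collidine at −20 °C acetylates the primary hydroxyl to give (2Z,4R,5R)-4-hydroxy-5-[(4-methoxybenzyl)oxy]-3-methylhepta-2,6-dien-1-yl acetate F3.
- Et3SiCl and imidazole give the triethylsilyl ether (2Z,4R,5R)-5-[(4-methoxybenzyl)oxy]-3-methyl-4-(triethylsilyloxy)hepta-2,6-dien-1-yl acetate F4.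
- Buffered DDQ frees O5 to give (2Z,4R,5R)-5-hydroxy-3-methyl-4-(triethylsilyloxy)hepta-2,6-dien-1-yl acetate F5.
- Silylation with chlorosilane 18 and imidazole gives the O5 silyl ether of F5 carrying the (2Z,4S)-4-acetoxy-7-methylocta-2,6-dien-3-ylmethyl(dimethyl)silyl group F6.
- Ring-closing metathesis with the second-generation Grubbs catalyst gives the six-membered cyclic allylsiloxane with an open-chain Z allylic acetate F7.
- SnCl4 in CH2Cl2 at −78 °C then ionises the primary allylic acetate and the tethered allylsilane closes the ring, an intramolecular Hosomi–Sakurai-type allylation of an allylic ester; aqueous work-up returns 22.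

Step 2. Enantio- and diastereofacial control may be poor with acrolein, and conjugate addition or polymerisation of the aldehyde may compete. The fallback sets out from 2 and 3 and returns at 5. BF3·OEt2 in CH2Cl2 at −78 °C gives the racemic threo adduct, that is 5 together with its enantiomer (5S)-5-[(1S)-1-hydroxyprop-2-en-1-yl]-4-methylfuran-2(5H)-one F8. A Sharpless kinetic resolution (Ti(Oi-Pr)4, D-(−)-diisopropyl tartrate, t-BuOOH, 4 Å sieves, −20 °C) should then epoxidise F8 to the erythro epoxy alcohol (5S)-5-{(R)-hydroxy[(2S)-oxiran-2-yl]methyl}-4-methylfuran-2(5H)-one F9 and leave 5 unreacted.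

Step 14. Acylation of the two hindered hydroxyls may be slow, which gives time for isomerisation of angelate to tiglate and for base-induced migration of the epoxide toward the C4 alkoxide. The fallback sets out from 24 and returns at 25. Both hydroxyls are esterified with the unhindered 2-[bis(2,2,2-trifluoroethoxy)phosphoryl]propanoic acid (N,N'-diisopropylcarbodiimide, DMAP) to give the bis(phosphonopropanoate) F10. A double Still–Gennari olefination with acetaldehyde (KN(SiMe3)2, 18-crown-6, THF, −78 °C) then builds both Z-configured 2-methylbut-2-enoates on the molecule.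

Further compounds
F1 | step 11 | (5R)-5-{(1R)-1-[(4-methoxybenzyl)oxy]prop-2-en-1-yl}-4-methylfuran-2(5H)-one | C=C[C@@H](OCc1ccc(OC)cc1)[C@@H]1OC(=O)C=C1C
F2 | step 11 | (2Z,4R,5R)-5-[(4-methoxybenzyl)oxy]-3-methylhepta-2,6-diene-1,4-diol | C=C[C@@H](OCc1ccc(OC)cc1)[C@H](O)/C(C)=C\CO
F3 | step 11 | (2Z,4R,5R)-4-hydroxy-5-[(4-methoxybenzyl)oxy]-3-methylhepta-2,6-dien-1-yl acetate | C=C[C@@H](OCc1ccc(OC)cc1)[C@H](O)/C(C)=C\COC(C)=O
F4 | step 11 | (2Z,4R,5R)-5-[(4-methoxybenzyl)oxy]-3-methyl-4-(triethylsilyloxy)hepta-2,6-dien-1-yl acetate | C=C[C@@H](OCc1ccc(OC)cc1)[C@H](O[Si](CC)(CC)CC)/C(C)=C\COC(C)=O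
F5 | step 11 | (2Z,4R,5R)-5-hydroxy-3-methyl-4-(triethylsilyloxy)hepta-2,6-dien-1-yl acetate | C=C[C@@H](O)[C@H](O[Si](CC)(CC)CC)/C(C)=C\COC(C)=O
F6 | step 11 | O5 silyl ether of F5 formed with chlorosilane 18 | C=C[C@@H](O[Si](C)(C)C/C(=C\C)[C@H](CC=C(C)C)OC(C)=O)[C@H](O[Si](CC)(CC)CC)/C(C)=C\COC(C)=O
F7 | step 11 | six-membered cyclic allylsiloxane from ring-closing metathesis of F6 | CC(=O)O[C@@H](CC=C(C)C)C1=C[C@@H](O[Si](C)(C)C1)[C@H](O[Si](CC)(CC)CC)/C(C)=C\COC(C)=O
F8 | step 2 | (5S)-5-[(1S)-1-hydroxyprop-2-en-1-yl]-4-methylfuran-2(5H)-one | C=C[C@H](O)[C@H]1OC(=O)C=C1C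
F9 | step 2 | (5S)-5-{(R)-hydroxy[(2S)-oxiran-2-yl]methyl}-4-methylfuran-2(5H)-one | O[C@@H]([C@@H]1CO1)[C@H]2OC(=O)C=C2C
F10 | step 14 | bis{2-[bis(2,2,2-trifluoroethoxy)phosphoryl]propanoate} of 24 (phosphonate α-carbons unspecified) | C=C([C@H](CC=C(C)C)OC(C)=O)[C@@H]1C[C@@H]2O[C@]2(C)[C@@H](OC(=O)C(C)P(=O)(OCC(F)(F)F)OCC(F)(F)F)[C@@H]1OC(=O)C(C)P(=O)(OCC(F)(F)F)OCC(F)(F)F
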